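- Percentages add up: whatever part of the substrate charged is not product at a reading stands somewhere else, so the product column shows how much is still to be shared out.

| flask | substrate | partner | capture agent | protic impurity | remark | time |
|---|---|---|---|---|---|---|
| Sunday's | 42 mM | 2.5 equiv | 28 mM | 4.2 mM | run made earlier |  |
| Wednesday's | 42 mM | 2.5 equiv | 63 mM | 4.2 mM | run made earlier |  |
| Tuesday's | 63 mM | 2.5 equiv | 42 mM | 4.2 mM | run made earlier |  |
| flask | 42 mM | 2.50 equiv | 42.0 mM | 4.20 mM |  | 4.0 h |

- Sunday's (time / h: intermediate C / %, product / %): 0.0500: 9.7, 52.6; 0.100: 12.8, 59.8; 0.200: 12.5, 61.6; 0.500: 9.8, 61.5; 1.00: 5.0, 62.4; 2.00: 2.3, 63.3; 5.00: 0, 64.4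
- Wednesday's (time / h: intermediate C / %, product / %): 0.0500: 6.3, 52.6; 0.100: 7.2, 57.9; 0.200: 6.9, 59.3; 0.500: 4.4, 60.1; 1.00: 3.4, 60.5; 2.00: 0.5, 60.7; 5.00: 0, 60.6
- Tuesday's (time / h: intermediate C / %, product / %): 0.0500: 15.1, 45.4; 0.167: 16.8, 51.1; 0.500: 12.6, 51.6; 1.50: 4.7, 52.2; 5.00: 0.3, 53.2

(standard deviation of a reading: 0.5 percentage points)

- time, not beyond 4.0 h, at which the flask holds most intermediate C
- the amount of intermediate C, in percent of the substrate charged, at that time

- Sunday's and Wednesday's runs charge the substrate and partner of this flask and differ from it in capture agent. By 0.100 h they hold 59.8% and 57.9% of product, and Sunday's run reads 64.4% at 5.00 h.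
- This reckoning takes that fast step as finished and works with the free share it leaves, the part that is not product: 40.2% on Sunday, 42.1% on Wednesday, on average 41.2%.
- Both runs read most intermediate C at 0.100 h, Sunday's reading there standing above the next one and Wednesday's too. The free share minus C is an unseen rest, 27.4% on Sunday and 34.9% on Wednesday.
- The balance charge is the capture-agent charge times C over that unseen rest, a selectivity factor written as a charge. It reads 13.1 mM on Sunday and 13.0 mM on Wednesday, though Wednesday charges 63 mM of capture agent against Sunday's 28 mM, each reading carrying a scatter of 0.5 percentage points. Their mean is 13.0 mM.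
- Tuesday's run, with more substrate and partner, reads 22.0 mM, so the balance charge is held to 42 mM of substrate at 2.50 equiv of partner.
- For this flask, with 42.0 mM of capture agent, C is the free share times balance charge over balance charge plus capture charge: 9.75%, near 0.100 h.
- The forecast, apart from this reckoning in both numbers, says “C then decays slowly” and gives 10% at 0.13 h.
- The flask gives 9.70% at 0.111 h.

    partner + intermediate A ⇌ intermediate C (K = 150 M⁻¹, k = 0.0720 M⁻¹ s⁻¹)
    substrate → product (k = 0.0130 s⁻¹)
    capture agent + intermediate A → trapped intermediate (k = 0.430 M⁻¹ s⁻¹)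
    substrate ⇌ intermediate B (K = 0.780, k = 0.00620 s⁻¹)
    partner + protic impurity → quenched reagent (k = 0.780 M⁻¹ s⁻¹)
    substrate + partner ⇌ intermediate A (K = 58.0 M⁻¹, k = 0.100 M⁻¹ s⁻¹)

- At that time this flask holds 58.2% of product and 9.70% of intermediate C, with 27.5% of trapped intermediate inside the unseen rest. Its balance charge therefore comes to 12.7 mM, beside the 13.0 mM read from the runs. The neighbouring flask is charged like this one but with 110 mM of capture agent. The same free share and balance charge give it 4.35% of intermediate C, and its highest amount stands at 4.39%.

The data are calculated for an exercise.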